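A direct plan would copy the presumed biogenesis: a syn-5,6:7,8-diepoxide of 2-[2-(4-methoxyphenyl)ethyl]-5,6,7,8-tetrahydrochromone (A1) would be opened twice by 6,7-dihydroxy-2-(2-phenylethyl)chromone (A2), so that the dioxepine would close last by two SN2 displacements at C5 and C7.
A1 would come from a chiral cyclohexenone acetal (A3) cut out of quinic acid, annulated with an ynal to the trans-5,6-dihydrodiol A4, then epoxidised and cyclodehydrated.
One weak point would be the degradation of quinic acid to A3: four operations that only remove carbon and oxygen and add no complexity.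
A second would be the conversion of A4 into A1 (hydroxyl-directed epoxidation, then closure of a trans-diol to the second epoxide): the face selectivity and the choice of which hydroxyl is displaced would rest on analogy, on intermediates one dehydration away from an aromatic chromone.
The weakest would be the final union of A1 with A2: which phenol attacks first, C5 against C8, bridging against oligomerisation and the stability of A1 would all depend on small biases, in the last step and on both advanced fragments.

Plan of the new route: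
Ring A carries at C5–C8 the all-trans oxygen pattern of C1–C4 of a β-D-glucopyranoside (C8a = C5 of glucose), so C5–C8a are taken from diacetone-D-glucose and C2–C4a with the side chain from a β-diketone.
The retrosynthesis cuts the aryl C–O bonds O–C7' and O–C6' (two SNAr reactions), C4a–C5 (aldol), C4a–C8a (Claisen) and O1–C8a (cyclodehydration).
The only free hydroxyl of diacetone glucose (O3, later on C7) displaces the fluoride para to the nitro group of a 4,5-difluoro-2-nitrobenzoate; ester and nitro group then become the aromatic chromone, which leaves the second fluoride para to the C4' carbonyl.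
Excision of C6 gives a lactone acetal that a diketone dianion turns into the carbocycle; because C4a lies between the C4 and C8a carbonyls, the aldol that creates C5 is reversible, and the C5 and C7 oxygens can become cis-1,3-diaxial.
The C5 alkoxide then closes the bridging dioxepine at C7', and acid closes the γ-pyranone of ring A last; the rings arise in the order aromatic chromone, carbocycle, dioxepine, pyranone A.
No epoxide, dihydrodiol or tetrahydrochromone precedes the bridge, the regiochemistry of both ether bonds is fixed by the activating groups of the arene, and C6–C8 come with glucose.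

Key step: step 10

Remark: the (+)-enantiomer is taken to be the (5R,6S,7R,8S) isomer of the SMILES. Ring A locants (C2–C8a) refer to the tetrahydrochromone, primed locants to the aromatic chromone. Compounds 7–11 are drawn as α-anomers; the β-anomers would be carried along, since C1 becomes the aldehyde carbon in step 9.

Step 1
Reactants: 1 1,2:5,6-di-O-isopropylidene-α-D-glucofuranose; 2 methyl 4,5-difluoro-2-nitrobenzoate
Product: 3 3-O-[2-fluoro-5-(methoxycarbonyl)-4-nitrophenyl]-1,2:5,6-di-O-isopropylidene-α-D-glucofuranose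
Conditions: NaH (1.1 equiv), THF, 0 °C; 2 (1.05 equiv), −20 to 0 °C
Reagents that add atoms: none
Why: SNAr (addition–elimination) by the single free alkoxide of 1, in which the fluoride para to the nitro group should be displaced in preference to the one para to the ester, so that O3 of glucose (the future C7 oxygen) ends on the future C6'; no stereocentre is touched.

Step 2
Reactants: 3 aryl ether from step 1; 4 4-phenylbutan-2-one
Product: 6 3-O-[7-fluoro-4-oxo-2-(2-phenylethyl)-4H-chromen-6-yl]-1,2:5,6-di-O-isopropylidene-α-D-glucofuranose, via 1,3-diketone 5 (not isolated)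
Conditions: 4 (2.5 equiv), LiN(i-Pr)2 (2.6 equiv), THF, −78 °C; 3, −78 to −20 °C; aq. NH4Cl; crude 5, K2CO3, DMF, 60 °C
Reagents that add atoms: none
Why: Crossed Claisen condensation of the kinetic (methyl-side) lithium enolate of 4 with the aryl ester gives the 1,3-diketone, whose enolate oxygen displaces the ortho nitro group (intramolecular SNAr, denitrocyclisation, six-membered) to close the chromone, which places the remaining fluoride para to the chromone carbonyl.

Step 3
Reactants: 6 chromone-bearing diacetone glucose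
Product: 7 methyl 3-O-[7-fluoro-4-oxo-2-(2-phenylethyl)-4H-chromen-6-yl]-α-D-glucopyranoside
Conditions: HCl (1.25 M in MeOH), 60 °C
Reagents that add atoms: methanol CO
Why: Fischer glycosidation under thermodynamic control: acid methanolysis removes both acetonides and equilibrates the furanosides to the methyl pyranosides, which frees O6 for the excision of C6 while aryl ether and chromone are acid-stable; the new anomeric centre is irrelevant later.

Step 4
Reactants: 7 methyl glucopyranoside
Product: 8 methyl 6-deoxy-6-iodo-3-O-[7-fluoro-4-oxo-2-(2-phenylethyl)-4H-chromen-6-yl]-α-D-glucopyranoside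
Conditions: I2, PPh3, imidazole, THF, 60 °C
Reagents that add atoms: iodine [I][I]
Why: Garegg–Samuelsson (Appel-type) iodination, selective for the primary hydroxyl over the two hindered secondary ones.

Step 5
Reactants: 8 6-iodide
Product: 9 methyl 6-deoxy-6-iodo-2,4-bis-O-(methoxymethyl)-3-O-[7-fluoro-4-oxo-2-(2-phenylethyl)-4H-chromen-6-yl]-α-D-glucopyranoside
Conditions: MeOCH2Cl (6 equiv), i-Pr2NEt (8 equiv), n-Bu4NI (cat.), ClCH2CH2Cl, 50 °C
Reagents that add atoms: chloromethyl methyl ether COCCl
Why: Acetal protection (methoxymethylation) with an amine base only, so that no alkoxide is formed next to the aryl fluoride; the two ethers cannot migrate and should survive strong base, which the later alkoxide chemistry at C5 requires.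

Step 6
Reactants: 9 bis-MOM iodide
Product: 10 methyl 6-deoxy-2,4-bis-O-(methoxymethyl)-3-O-[7-fluoro-4-oxo-2-(2-phenylethyl)-4H-chromen-6-yl]-α-D-xylo-hex-5-enopyranoside
Conditions: AgF (3 equiv), pyridine, rt, dark
Reagents that add atoms: none
Why: Silver-assisted dehydroiodination (E2) to the exocyclic enol ether, the standard entry to hex-5-enopyranosides, under conditions too mild to attack the aryl fluoride.

Step 7
Reactants: 10 hex-5-enopyranoside
Product: 11 6-methoxy-3,5-bis(methoxymethoxy)-4-{[7-fluoro-4-oxo-2-(2-phenylethyl)-4H-chromen-6-yl]oxy}oxan-2-one (δ-lactone; C2 = former C5 of glucose, C3–C5 with the D-xylo configuration of glucose C4–C2, C6 = former anomeric carbon)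
Conditions: O3, CH2Cl2, −78 °C (to first blue tinge); Me2S, −78 °C to rt
Reagents that add atoms: ozone [O-][O+]=O
Why: Ozonolysis of the electron-rich exocyclic enol ether excises C6 as formaldehyde and leaves C5 of glucose as a lactone carbonyl (future C8a), while the anomeric carbon (future C5) stays masked as a mixed acetal; the chromone alkene and the arenes should react far more slowly.

Step 8
Reactants: 12 pentane-2,4-dione; 13 4-methoxybenzyl chloride
Product: 14 6-(4-methoxyphenyl)hexane-2,4-dione
Conditions: NaH (1.05 equiv), THF, 0 °C; n-BuLi (1.05 equiv), 0 °C; 13 (0.95 equiv), −78 to 0 °C; aq. HCl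
Reagents that add atoms: none
Why: γ-Alkylation of a β-diketone dianion, which reacts at the terminal, more basic carbanion.

Step 9
Reactants: 11 lactone acetal; 14 6-(4-methoxyphenyl)hexane-2,4-dione
Product: 17 3-hydroxy-4,6-bis(methoxymethoxy)-2-[5-(4-methoxyphenyl)-3-oxopentanoyl]-5-{[7-fluoro-4-oxo-2-(2-phenylethyl)-4H-chromen-6-yl]oxy}cyclohexan-1-one (ring A numbering: C8a ketone, C4a acyl, C5 carbinol as 5R/5S mixture, C6–C8 as in the target; enolised β-triketone), via hemiketal adduct 15 (not isolated), via open-chain keto aldehyde 16 (not isolated)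
Conditions: 14 (1.05 equiv), LiN(i-Pr)2 (2.1 equiv), THF, −78 to 0 °C; 11, −78 °C, then to −20 °C; AcOH, −40 °C; pH 7 buffer; toluene azeotrope
Reagents that add atoms: none
Why: Claisen-type γ-acylation of the diketone dianion by the lactone gives a lithium hemiketalate that is stable at −78 °C; on warming it opens, the hemiacetal alkoxide expels methoxide to unmask the C5 aldehyde, and the β-triketone carbanion C4a closes the six-membered ring by intramolecular aldol addition (6-enolexo, the ring closure of the Ferrier carbocyclisation); C6–C8 come unchanged from D-glucose and C5 is deliberately left as a mixture.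

Step 10
Reactants: 17 cyclic aldol (5R/5S mixture)
Product: 19 bridged β-triketone, (5R,6S,7R,8S) in ring A numbering, in which the C5 oxygen is bonded to C7' in place of fluorine (1,5-benzodioxepine spanning C5 and C7; C4a–H between the C8a ketone and the 5-(4-methoxyphenyl)-3-oxopentanoyl group; C6 and C8 as MOM ethers), via 5R aldolate 18 (not isolated)
Conditions: KN(SiMe3)2 (2.7 equiv), 18-crown-6 (3 equiv), THF (0.01 M), −78 °C to rt; AcOH
Reagents that add atoms: none
Why: Proposed new method: with slightly less than three equivalents of base the material is spread between the trianion (C3 and C4a enolates, C5 alkoxide) and dianions that keep hydrogen on C4a, and in the latter the C5 alkoxide undergoes retro-aldol cleavage to the open-chain triketonate aldehyde and re-closure, so that the 5R and 5S aldolates interconvert (thermodynamic aldol equilibration of a β-hydroxy β-triketone). Only the 5R alkoxide, cis-1,3-diaxial to the aryloxy group on C7 in the all-axial half-chair, can reach C7' of the fluorochromone, where it displaces fluoride para to the chromone carbonyl by intramolecular SNAr through a Meisenheimer complex; this irreversible step closes the seven-membered 1,5-benzodioxepine across C5 and C7 (bridged bicyclo[4.3.1] system) and drains the equilibrium (dynamic diastereoconvergent trapping). The closest known reaction types are alkoxide SNAr on 7-fluorochromones and 4-fluoroaryl ketones, the bridging of cis-1,3-diols by ortho-dihaloarenes, and the epimerisation of aldols by retro-aldol cleavage. C5 is controlled by the tether (the 5S alkoxide cannot reach the ring), while C6, C7 and C8 are not enolisable in the triketonate and stay as set by D-glucose. The step needs O5 to attack before O6 or O8 (secured by the MOM ethers, since free neighbours would close a six-membered benzodioxane), alkoxide before enolate oxygen (the delocalised triketonate is a far weaker nucleophile) and substitution before dehydration (the C5 oxygen is held as an alkoxide, which cannot leave, and no methoxide remains after the solvent exchange of step 9).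

Step 11
Reactants: 19 bridged β-triketone
Product: 21 (+)-4'-methoxyaquisinenone G, via bridged pyranone bis-MOM ether 20 (not isolated)
Conditions: CF3CO2H/CH2Cl2 (1:1), 0 °C to rt; then H2O (5 vol %), rt
Reagents that add atoms: none
Why: Acid-catalysed cyclodehydration of the 1,3,5-triketone closes the γ-pyranone of ring A (O1–C8a), after which C4a bears no hydrogen and the C5 aryl ether can no longer open by retro-oxa-Michael reaction (any opened material can only re-close cis and then aromatise), and the same acid hydrolyses the two MOM acetals; no stereocentre is affected.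

**Compound list**
1 | 1,2:5,6-di-O-isopropylidene-α-D-glucofuranose | CC1(C)O[C@H]2O[C@H]([C@H]3COC(C)(C)O3)[C@H](O)[C@H]2O1 | starting material
2 | methyl 4,5-difluoro-2-nitrobenzoate | COC(=O)c1cc(F)c(F)cc1[N+](=O)[O-] | starting material
3 | 3-O-[2-fluoro-5-(methoxycarbonyl)-4-nitrophenyl]-1,2:5,6-di-O-isopropylidene-α-D-glucofuranose | CC1(C)O[C@H]2O[C@H]([C@H]3COC(C)(C)O3)[C@H](Oc3cc(C(=O)OC)c([N+](=O)[O-])cc3F)[C@H]2O1 | intermediate
4 | 4-phenylbutan-2-one | CC(=O)CCc1ccccc1 | starting material
5 | 3-O-[2-fluoro-4-nitro-5-(3-oxo-5-phenylpentanoyl)phenyl]-1,2:5,6-di-O-isopropylidene-α-D-glucofuranose | CC1(C)O[C@H]2O[C@H]([C@H]3COC(C)(C)O3)[C@H](Oc3cc(C(=O)CC(=O)CCc4ccccc4)c([N+](=O)[O-])cc3F)[C@H]2O1 | intermediate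
6 | 3-O-[7-fluoro-4-oxo-2-(2-phenylethyl)-4H-chromen-6-yl]-1,2:5,6-di-O-isopropylidene-α-D-glucofuranose | CC1(C)O[C@H]2O[C@H]([C@H]3COC(C)(C)O3)[C@H](Oc3cc4c(=O)cc(CCc5ccccc5)oc4cc3F)[C@H]2O1 | intermediate
7 | methyl 3-O-[7-fluoro-4-oxo-2-(2-phenylethyl)-4H-chromen-6-yl]-α-D-glucopyranoside | OC[C@H]1O[C@H](OC)[C@H](O)[C@@H](Oc2cc3c(=O)cc(CCc4ccccc4)oc3cc2F)[C@@H]1O | intermediate
8 | methyl 6-deoxy-6-iodo-3-O-[7-fluoro-4-oxo-2-(2-phenylethyl)-4H-chromen-6-yl]-α-D-glucopyranoside | IC[C@H]1O[C@H](OC)[C@H](O)[C@@H](Oc2cc3c(=O)cc(CCc4ccccc4)oc3cc2F)[C@@H]1O | intermediate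
9 | methyl 6-deoxy-6-iodo-2,4-bis-O-(methoxymethyl)-3-O-[7-fluoro-4-oxo-2-(2-phenylethyl)-4H-chromen-6-yl]-α-D-glucopyranoside | IC[C@H]1O[C@H](OC)[C@H](OCOC)[C@@H](Oc2cc3c(=O)cc(CCc4ccccc4)oc3cc2F)[C@@H]1OCOC | intermediate
10 | methyl 6-deoxy-2,4-bis-O-(methoxymethyl)-3-O-[7-fluoro-4-oxo-2-(2-phenylethyl)-4H-chromen-6-yl]-α-D-xylo-hex-5-enopyranoside | C=C1O[C@H](OC)[C@H](OCOC)[C@@H](Oc2cc3c(=O)cc(CCc4ccccc4)oc3cc2F)[C@@H]1OCOC | intermediate
11 | 6-methoxy-3,5-bis(methoxymethoxy)-4-{[7-fluoro-4-oxo-2-(2-phenylethyl)-4H-chromen-6-yl]oxy}oxan-2-one (D-xylo lactone acetal) | O=C1O[C@H](OC)[C@H](OCOC)[C@@H](Oc2cc3c(=O)cc(CCc4ccccc4)oc3cc2F)[C@@H]1OCOC | intermediate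
12 | pentane-2,4-dione | CC(=O)CC(C)=O | starting material
13 | 4-methoxybenzyl chloride | COc1ccc(CCl)cc1 | starting material
14 | 6-(4-methoxyphenyl)hexane-2,4-dione | CC(=O)CC(=O)CCc1ccc(OC)cc1 | intermediate
15 | hemiketal adduct of 11 and 14 (2-hydroxy-2-[6-(4-methoxyphenyl)-2,4-dioxohexyl] derivative of the oxane of 11) | OC1(CC(=O)CC(=O)CCc2ccc(OC)cc2)O[C@H](OC)[C@H](OCOC)[C@@H](Oc2cc3c(=O)cc(CCc4ccccc4)oc3cc2F)[C@@H]1OCOC | intermediate
16 | open-chain keto aldehyde: D-xylo-configured 3-aryloxy-2,4-bis(methoxymethoxy)-11-(4-methoxyphenyl)-5,7,9-trioxoundecanal (aryl = 7-fluoro-4-oxo-2-(2-phenylethyl)-4H-chromen-6-yl) | O=C[C@H](OCOC)[C@@H](Oc1cc2c(=O)cc(CCc3ccccc3)oc2cc1F)[C@H](OCOC)C(=O)CC(=O)CC(=O)CCc1ccc(OC)cc1 | intermediate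
17 | 3-hydroxy-4,6-bis(methoxymethoxy)-2-[5-(4-methoxyphenyl)-3-oxopentanoyl]-5-{[7-fluoro-4-oxo-2-(2-phenylethyl)-4H-chromen-6-yl]oxy}cyclohexan-1-one (5R/5S mixture in ring A numbering) | OC1[C@H](OCOC)[C@@H](Oc2cc3c(=O)cc(CCc4ccccc4)oc3cc2F)[C@H](OCOC)C(=O)C1C(=O)CC(=O)CCc1ccc(OC)cc1 | intermediate
18 | (5R)-epimer of 17, present as its potassium alkoxide | O[C@H]1[C@H](OCOC)[C@@H](Oc2cc3c(=O)cc(CCc4ccccc4)oc3cc2F)[C@H](OCOC)C(=O)C1C(=O)CC(=O)CCc1ccc(OC)cc1 | intermediate
19 | bridged β-triketone, (5R,6S,7R,8S) in ring A numbering (C5–O–C7' and C7–O–C6' ether bonds, C6 and C8 MOM ethers, C8a ketone, C4a 5-(4-methoxyphenyl)-3-oxopentanoyl) | O2[C@H]1[C@H](OCOC)[C@@H](Oc3cc4c(=O)cc(CCc5ccccc5)oc4cc32)[C@H](OCOC)C(=O)C1C(=O)CC(=O)CCc1ccc(OC)cc1 | intermediate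
20 | 6,8-bis-O-(methoxymethyl) ether of 21 | COc1ccc(CCc2cc(=O)c3c(o2)[C@@H](OCOC)[C@@H]2Oc4cc5c(=O)cc(CCc6ccccc6)oc5cc4O[C@H]3[C@@H]2OCOC)cc1 | intermediate
21 | (+)-4'-methoxyaquisinenone G, (5R,6S,7R,8S) | COc1ccc(CCc2cc(=O)c3c(o2)[C@@H](O)[C@@H]2Oc4cc5c(=O)cc(CCc6ccccc6)oc5cc4O[C@H]3[C@@H]2O)cc1 | target

Total step count: 11. Longest linear sequence: 10 steps (steps 1–7 and 9–11, from diacetone-D-glucose); step 8 is a one-step side branch.

Steps most likely to fail:

Step 10. After retro-aldol opening, the aldehyde may lose the C7 aryloxy group by β-elimination or epimerise at C6, the aldol may dehydrate through the C4a enolate, or the bridging substitution may be too slow to compete. The fallback sets out from 17 and comes back at 20, and removes the retro-aldol pathway before the ether is closed. 17 would be cyclodehydrated with a catalytic amount of TsOH over molecular sieves (CH2Cl2, rt) to the 5-hydroxy-6,8-bis(methoxymethoxy)-7-aryloxy-5,6,7,8-tetrahydrochromone F1 (C5 epimers). F1 would be oxidised with Dess–Martin periodinane to the 5-ketone F2. Reduction with NaBH4 and CeCl3·7H2O should deliver hydride axially and give the trans-5,6 (5R) alcohol F3; a Mitsunobu inversion would correct the opposite outcome. The potassium alkoxide of F3 (KN(SiMe3)2, THF) would then close the dioxepine by the same SNAr to give 20.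

Step 9. The dianion may add to the chromone carbonyl or deprotonate its side-chain methylene instead of acylating the lactone, the unmasked aldehyde may eliminate before the aldol closes, or the aldol may dehydrate on work-up. The fallback sets out from 11 and comes back at 17, and forms the two C–C bonds in the opposite order so that the aldehyde never meets a strong base. 11 would be opened with methanol and a catalytic amount of Et3N to the open-chain methyl ester aldehyde F4. The bis(trimethylsilyl) dienol ether F5, made from 14 with Me3SiOSO2CF3 and Et3N, would be added to the aldehyde in a BF3·OEt2-mediated vinylogous Mukaiyama aldol reaction (γ-attack) to give, after desilylation, the δ-hydroxy β-diketone F6. F6 would be closed to 17 by Dieckmann-type acylation of its trianion (LiN(i-Pr)2, 3.2 equiv, THF, −78 to 0 °C).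

Step 2. The enolate may transfer an electron to, or add to, the nitroarene instead of condensing with the hindered ester, and fluoride instead of nitrite may be displaced in the ring closure. The fallback sets out from 1 and comes back at 6, and avoids nitro chemistry. Commercial 1-(5-bromo-4-fluoro-2-hydroxyphenyl)ethanone would be condensed with ethyl 3-phenylpropanoate (NaH, THF, reflux) to the diketone F7 and cyclodehydrated (HCl, MeOH) to 6-bromo-7-fluoro-2-(2-phenylethyl)-4H-chromen-4-one F8. 1 would then be O-arylated at the C–Br bond of F8 by palladium-catalysed C–O coupling (Pd(OAc)2 as divalent palladium precatalyst reduced in the flask to zerovalent palladium, the ligand RockPhos, Cs2CO3, toluene, 90 °C) to give 6. The weak, insoluble base is chosen so that uncatalysed attack of the alkoxide on the fluoride stays slow.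

**Further compounds**
F1 | step 10 | 5-hydroxy-6,8-bis(methoxymethoxy)-7-{[7-fluoro-4-oxo-2-(2-phenylethyl)-4H-chromen-6-yl]oxy}-2-[2-(4-methoxyphenyl)ethyl]-5,6,7,8-tetrahydro-4H-chromen-4-one (C5 epimers; 6S,7R,8S) | COc1ccc(CCc2cc(=O)c3c(o2)[C@@H](OCOC)[C@H](Oc2cc4c(=O)cc(CCc5ccccc5)oc4cc2F)[C@@H](OCOC)C3O)cc1
F2 | step 10 | 5-oxo analogue of F1 (7,8-dihydro-4H-chromene-4,5(6H)-dione) | COc1ccc(CCc2cc(=O)c3c(o2)[C@@H](OCOC)[C@H](Oc2cc4c(=O)cc(CCc5ccccc5)oc4cc2F)[C@@H](OCOC)C3=O)cc1
F3 | step 10 | (5R)-epimer of F1 | COc1ccc(CCc2cc(=O)c3c(o2)[C@@H](OCOC)[C@H](Oc2cc4c(=O)cc(CCc5ccccc5)oc4cc2F)[C@@H](OCOC)[C@@H]3O)cc1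
F4 | step 9 | methyl D-xylo-3-{[7-fluoro-4-oxo-2-(2-phenylethyl)-4H-chromen-6-yl]oxy}-2,4-bis(methoxymethoxy)-5-oxopentanoate (aldehyde ester) | O=C[C@H](OCOC)[C@@H](Oc1cc2c(=O)cc(CCc3ccccc3)oc2cc1F)[C@H](OCOC)C(=O)OC
F5 | step 9 | 6-(4-methoxyphenyl)-2,4-bis(trimethylsilyloxy)hexa-1,3-diene | C=C(O[Si](C)(C)C)C=C(O[Si](C)(C)C)CCc1ccc(OC)cc1
F6 | step 9 | methyl 3-aryloxy-5-hydroxy-2,4-bis(methoxymethoxy)-11-(4-methoxyphenyl)-7,9-dioxoundecanoate (C5 epimers; aryl as in F4) | OC(CC(=O)CC(=O)CCc1ccc(OC)cc1)[C@H](OCOC)[C@@H](Oc1cc2c(=O)cc(CCc3ccccc3)oc2cc1F)[C@H](OCOC)C(=O)OC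
F7 | step 2 | 1-(5-bromo-4-fluoro-2-hydroxyphenyl)-5-phenylpentane-1,3-dione | O=C(CC(=O)CCc1ccccc1)c1cc(Br)c(F)cc1O
F8 | step 2 | 6-bromo-7-fluoro-2-(2-phenylethyl)-4H-chromen-4-one | O=c1cc(CCc2ccccc2)oc2cc(F)c(Br)cc12
A1 | direct plan | (5S,6S,7S,8S)-5,6:7,8-diepoxy-2-[2-(4-methoxyphenyl)ethyl]-5,6,7,8-tetrahydro-4H-chromen-4-one | COc1ccc(CCc2cc(=O)c3c(o2)[C@H]2O[C@H]2[C@H]2O[C@@H]32)cc1
A2 | direct plan | 6,7-dihydroxy-2-(2-phenylethyl)-4H-chromen-4-one | Oc1cc2oc(CCc3ccccc3)cc(=O)c2cc1O
A3 | direct plan | (4R,5R)-4,5-dihydroxycyclohex-2-en-1-one butane-2,3-diacetal | O=C1C=C[C@H]2O[C@](C)(OC)[C@@](C)(OC)O[C@@H]2C1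
A4 | direct plan | (5R,6R)-5,6-dihydroxy-2-[2-(4-methoxyphenyl)ethyl]-5,6-dihydro-4H-chromen-4-one | COc1ccc(CCc2cc(=O)c3c(o2)C=C[C@@H](O)[C@@H]3O)cc1
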